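The numbers in the tables were computed with constants of no real substance; noise was put on by code.

67.8 mM of target per litre of solution, crystals counted, is the reading in birch at 8.00 h, and alpha's whole charge, 50.0 mM, is less.

| setting | birch | eta | alpha |
|---|---|---|---|
| substrate | 0.22 M | 0.20 M | 0.060 M |
| partner | 3 equiv (fed, over 1.0 h) | 3.00 equiv (fed, over 1.0 h) | 6.00 equiv |
| remark | run made earlier; the fed solution adds 0.20 times the starting volume | the fed solution adds 0.20 times the starting volume | everything together at the start, the whole solution of partner included, so that from the start the volume is larger by 0.20 times the starting volume |
| time |  | 12 h | 12 h |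

- birch (time / h: target / %, substrate / %): 1.33: 13.9, 26.7; 2.50: 24.1, 19.8; 4.00: 30.2, 16.2; 5.00: 34.4, 13.4; 6.00: 36.6, 12.8; 8.00: 37.0, 9.6

(each reading ± 1 percentage point)

- what is said of target includes crystals
- amounts are per litre of the starting volume; all of the dose is in the solution fed
- crystals is a solid; its amount is given per volume of the solution
- candidate steps: adduct -> side product; adduct <-> target; crystals <-> target; substrate + partner <-> adduct
- where the amount of substrate changes, what is given in equivalents or mol% on it follows

- which one finishes higher in amount of target, in percent of the substrate charged ("neither" within 2 percentage points) (eta / alpha / neither)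
- amount of target at the end, in percent of the substrate charged, eta
- amount of target at the end, in percent of the substrate charged, alpha

On the quick number, the percentages of birch can't simply be carried over. Between 1.33 h and 2.50 h birch gained 10 percentage points of target while losing 6.9 points of substrate. Between 6.00 h and 8.00 h it gained 0.4 points, inside the scatter of 1 point, while losing 3.2 points. So target levelled off while substrate still went. If crystals are what holds target there, they answer to concentration, not to percent.

The measure to carry is therefore the strength s, the substrate charged per litre of solution once the partner's solution is in: the starting concentration divided by 1.20. Birch has 183 mM and eta 167 mM, so eta is taken as birch again, near 37.0 %. Alpha's s lies a factor 3.66 below birch's. This reckoning puts eta ahead and gives no figure for alpha.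

The forecast also has eta ahead, with eta at 37 % and alpha at 29 %, since alpha “probably forms little or no crystal”.

The flasks give eta 33.6 % and alpha 9.97 %, which leaves alpha 19 points under the forecast.

    adduct → side product (k = 0.140 h⁻¹)
    adduct ⇌ target (K = 0.450, k = 0.460 h⁻¹)
    crystals ⇌ target, rate k3*(cs3 - [target]) while solid is left; crystals form when [target] > cs3 (solubility = 13.0 mM, k = 1.40 h⁻¹)
    substrate + partner ⇌ adduct (K = 4.90 M⁻¹, k = 16.0 M⁻¹ h⁻¹)

The ceiling for dissolved target (its solubility), 13 mM, divided by s is 7.78 % of the charge in eta and 26.0 % in alpha. Eta's target, crystals counted, stands above its ceiling, with 26.3 % as crystals, and alpha's stands below, with 0 %. Alpha ends so low mainly because its dissolved target falls back to adduct: with that way back taken away, alpha gives 75.0 % instead of 9.97 %. A neighbour of alpha charged at 0.015 M has s = 12.5 mM, under the ceiling, and ends with 0 % crystals and 7.08 % target.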